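The route rests on closing the cyclopentane that carries one CH2OH (ring C) last, by joining its CH(CH2OH) carbon to the allylic methylene of the cyclopentene (ring B). The key step is a dirhodium-carbenoid C–H insertion of an α-diazo seven-membered lactone. The lactone ties the future ring C carboxyl carbon to the CH2O group on the quaternary one-carbon bridge, so the carbene is held over the alkene face syn to that bridge. One operation should close ring C and set both of its CH stereocentres; lactone reduction then reveals both CH2OH groups. The precursor is a lactone-bridged N-Boc 8-azabicyclo[4.3.1]dec-2-ene fused to the cyclopentene.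

Key step: step 15

Remark (locants used below): side chain C1–C5 with carbinol C3; C6 = quaternary one-carbon bridge bearing C20H2OH and the chain; C7 = bridgehead CH; C8, C9 = ring A CH2; C10=C11 = alkene shared by rings A (cycloheptene) and B (cyclopentene); C12 = CH shared by rings B and C; C13, C14 = ring B CH2; C15 = CH bearing C21H2OH; C16 = ring C CH2; C17 = quaternary bridgehead; C18 (on C17) and C19 (on C7) = NCH2 of ring D (piperidine).

Remark (assumption): in step 4 the sense of induction is taken by analogy with cyclic enones ((S)-BINAP gives the 4S adduct); if it proved opposite, (R)-BINAP would be used.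

Step 1
Reactants: 1 methyl (3S)-3-hydroxypentanoate
Product: 2 (3S)-pentane-1,3-diol
Conditions: LiAlH4, THF, 0 °C → rt
Reagents that add atoms: none
Why: Hydride reduction of the ester to the primary alcohol; the bought C3 stereocentre is not touched.

Step 2
Reactants: 2 (3S)-pentane-1,3-diol
Product: 3 (3S)-1-iodopentan-3-ol
Conditions: I2, PPh3, imidazole, CH2Cl2, 0 °C
Reagents that add atoms: iodine II
Why: Appel-type (Garegg–Samuelsson) iodination, which should take the unhindered primary hydroxyl in preference to the secondary one.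

Step 3
Reactants: 3 (3S)-1-iodopentan-3-ol
Product: 4 (3S)-1-iodopentan-3-yl pivalate
Conditions: PivCl, pyridine, DMAP (cat.), CH2Cl2, 0 °C → rt
Reagents that add atoms: pivaloyl chloride CC(C)(C)C(=O)Cl
Why: DMAP-catalysed acylation of the secondary alcohol; the pivalate has no α-hydrogen, should resist the later amide bases and is removed by the final LiAlH4.

Step 4
Reactants: 5 tert-butyl 2-oxo-2,5-dihydro-1H-pyrrole-1-carboxylate
Product: 6 tert-butyl (4S)-4-ethenyl-2-oxopyrrolidine-1-carboxylate
Conditions: [Rh(cod)Cl]2 (2.5 mol%), (S)-BINAP (6 mol%), Et3N, dioxane/H2O (10:1), 60 °C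
Reagents that add atoms: potassium vinyltrifluoroborate C=C[B-](F)(F)F.[K+]
Why: Hayashi–Miyaura rhodium-catalysed asymmetric conjugate addition to the unsaturated N-Boc lactam; the chiral bisphosphine selects the alkene face and sets C7, the only stereocentre of the core made by catalysis.

Step 5
Reactants: 6 tert-butyl (4S)-4-ethenyl-2-oxopyrrolidine-1-carboxylate, 7 1,2-dibromocyclopent-1-ene
Product: 9 tert-butyl (4R)-4-[2-(2-bromocyclopent-1-en-1-yl)ethyl]-2-oxopyrrolidine-1-carboxylate, via B-alkyl-9-BBN adduct 8 (not isolated)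
Conditions: 9-BBN, THF, 0 °C → rt; then 7 (3 equiv), Pd(dppf)Cl2 (5 mol%), AsPh3, Cs2CO3, DMF/H2O, rt
Reagents that add atoms: none
Why: Anti-Markovnikov hydroboration of the vinyl group followed by B-alkyl Suzuki–Miyaura coupling; excess dibromide and the hindered tetrasubstituted product bromide should limit the reaction to mono-coupling, and C7 is unaffected.

Step 6
Reactants: 9 tert-butyl (4R)-4-[2-(2-bromocyclopent-1-en-1-yl)ethyl]-2-oxopyrrolidine-1-carboxylate, 4 (3S)-1-iodopentan-3-yl pivalate
Product: 10 tert-butyl (3R,4R)-4-[2-(2-bromocyclopent-1-en-1-yl)ethyl]-2-oxo-3-[(3S)-3-(pivaloyloxy)pentyl]pyrrolidine-1-carboxylate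
Conditions: LiHMDS, THF, −78 °C; then 4, DMPU, −78 → −30 °C
Reagents that add atoms: none
Why: SN2 alkylation of the lactam lithium enolate by the primary iodide, expected trans to the C7 substituent; the configuration at C6 is erased in the next step, so only the C5–C6 bond matters here.

Step 7
Reactants: 10 tert-butyl (3R,4R)-4-[2-(2-bromocyclopent-1-en-1-yl)ethyl]-2-oxo-3-[(3S)-3-(pivaloyloxy)pentyl]pyrrolidine-1-carboxylate
Product: 11 tert-butyl (3R,4R)-3-allyl-4-[2-(2-bromocyclopent-1-en-1-yl)ethyl]-2-oxo-3-[(3S)-3-(pivaloyloxy)pentyl]pyrrolidine-1-carboxylate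
Conditions: LiHMDS, THF, −78 °C; allyl bromide, −78 → −40 °C
Reagents that add atoms: allyl bromide C=CCBr
Why: Second enolate alkylation creates quaternary C6; allyl bromide should approach the planar enolate anti to the C7 side chain, so the allyl group (future C17–C18) ends trans and the pentyl chain cis to that side chain, which is the C6 configuration of the target (substrate control from C7).

Step 8
Reactants: 11 tert-butyl (3R,4R)-3-allyl-4-[2-(2-bromocyclopent-1-en-1-yl)ethyl]-2-oxo-3-[(3S)-3-(pivaloyloxy)pentyl]pyrrolidine-1-carboxylate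
Product: 12 tert-butyl N-{2-[2-(2-bromocyclopent-1-en-1-yl)ethyl]-3-(hydroxymethyl)-3-[(3S)-3-(pivaloyloxy)pentyl]hex-5-en-1-yl}carbamate (C6 and C7 as in 11)
Conditions: LiBH4, THF, 0 °C → rt
Reagents that add atoms: none
Why: Reductive ring opening of the activated N-acyl carbamate: hydride adds to the ring carbonyl, the hemiaminal collapses to the aldehyde, and a second hydride gives the C20 alcohol and the C19 NHBoc group; the hindered pivalate should survive at low temperature.

Step 9
Reactants: 12 tert-butyl N-{2-[2-(2-bromocyclopent-1-en-1-yl)ethyl]-3-(hydroxymethyl)-3-[(3S)-3-(pivaloyloxy)pentyl]hex-5-en-1-yl}carbamate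
Product: 13 acrylate ester of 12 at the C20 oxygen
Conditions: acryloyl chloride, iPr2NEt, CH2Cl2, −20 → 0 °C
Reagents that add atoms: acryloyl chloride C=CC(=O)Cl
Why: O-acylation of the neopentyl primary alcohol; the acrylate masks the C20 oxygen and brings in C21, C15 and C16 of the future lactone.

Step 10
Reactants: 13 acrylate ester of 12 at the C20 oxygen
Product: 15 tert-butyl 4-[(acryloyloxy)methyl]-5-[2-(2-bromocyclopent-1-en-1-yl)ethyl]-2-hydroxy-4-[(3S)-3-(pivaloyloxy)pentyl]piperidine-1-carboxylate (cyclic hemiaminal, both C18 epimers), via C18 aldehyde 14 (not isolated)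
Conditions: K2OsO4·2H2O (2 mol%), NaIO4, 2,6-lutidine, dioxane/H2O, 0 °C → rt
Reagents that add atoms: sodium periodate [Na+].[O-]I(=O)(=O)=O (source, through OsO4 and water, of the new C18 oxygen)
Why: Lemieux–Johnson cleavage of the electron-neutral terminal alkene, which should be faster than reaction of the electron-poor acrylate and the hindered bromoalkene; the δ-carbamoyl aldehyde closes spontaneously to the six-membered N-Boc hemiaminal (ring D).

Step 11
Reactants: 15 cyclic hemiaminal acrylate
Product: 17 bicyclic hemiaminal lactone (ring D N-Boc-2-hydroxypiperidine fused at C17–C6 to the seven-membered lactone C17–C16H2–C15H2–C21(=O)–O–C20H2–C6; mixture at C17 and C18), via pyrrolidine enamine 16 (not isolated)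
Conditions: pyrrolidine (1.5 equiv), 4 Å MS, MeCN, rt → 60 °C; then AcOH/H2O/THF, rt
Reagents that add atoms: none
Why: Intramolecular Stork enamine Michael addition: the enamine of the open aldehyde attacks the terminal carbon of the tethered acrylate (7-endo-trig, helped by the quaternary C6), forming C16–C17 and the lactone, and hydrolysis returns the aldehyde, which re-closes to the hemiaminal; the C17 configuration is irrelevant because C17 becomes trigonal in step 12.

Step 12
Reactants: 17 bicyclic hemiaminal lactone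
Product: 18 enecarbamate lactone (as 17 with C17=C18; N-Boc-1,2,3,4-tetrahydropyridine fused to the seven-membered lactone)
Conditions: (CF3CO)2O, 2,6-lutidine, toluene, 0 → 70 °C
Reagents that add atoms: none
Why: Dehydration of the N-Boc hemiaminal through its trifluoroacetate and the N-acyliminium ion; all stereoisomers of 17 converge on one enecarbamate.

Step 13
Reactants: 18 enecarbamate lactone
Product: 19 tetracyclic lactone (N-Boc 8-azabicyclo[4.3.1]dec-2-ene of rings A and D, cyclopentene ring B fused at C10=C11, seven-membered lactone bridging C17 and C6; C6, C7, C17 as in the target)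
Conditions: Pd(OAc)2 (10 mol%), PPh3 (25 mol%), HCO2Na (slow addition), Et4NCl, DMF, 85 °C
Reagents that add atoms: none
Why: Reductive Heck cyclisation: zerovalent palladium inserts into C11–Br, 7-exo-trig syn-carbopalladation of C17=C18 forms the C11–C17 bond and quaternary C17, and formate-derived hydride replaces palladium at C18 because no syn β-hydrogen exists; the C8–C9 tether lets C11 reach only the C17 face cis to the C7 side chain, so C17 is set by C7.

Step 14
Reactants: 19 tetracyclic lactone
Product: 21 α-diazo lactone (C15=N2), via α-trifluoroacetyl lactone 20 (not isolated)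
Conditions: LiHMDS, THF, −78 °C; CF3CO2CH2CF3; then MsN3, Et3N, H2O, MeCN, rt
Reagents that add atoms: methanesulfonyl azide CS(=O)(=O)N=[N+]=[N-]; 2,2,2-trifluoroethyl trifluoroacetate FC(F)(F)COC(=O)C(F)(F)F (leaves the COCF3 group in 20 only)
Why: Danheiser detrifluoroacetylative diazo transfer (Regitz type): C15 is the only enolisable carbon, its trifluoroacetyl derivative takes up the diazo group, and the activating acyl group leaves on the sulfonamide.

Step 15
Reactants: 21 α-diazo lactone
Product: 22 pentacyclic lactone (ring C closed by C12–C15; C12 and C15 as in the target; lactone C21(=O)–O–C20, N-Boc, C3 pivalate)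
Conditions: Rh2(O2CCPh3)4 (2 mol%), CH2Cl2, slow addition of 21 at −78 °C, then → 0 °C
Reagents that add atoms: none
Why: The dirhodium tetracarboxylate (divalent rhodium) expels N2 to give an electrophilic carbenoid at C15, which inserts into the allylic C12–H bond through a three-centre transition state with retention at C12; the closest known reaction is the intramolecular 1,5 C–H insertion of α-alkyl-α-diazo esters (Taber cyclopentane synthesis). Ring C closes as a five-membered ring through the new C12–C15 bond (carbene carbon, C16, C17, C11, C12). C15 is controlled by the lactone tether: C21 stays bonded through oxygen to C20 on C6, so C21 and C6 must end cis on ring C. C12 is controlled by the same tether, which holds the carbene over the alkene face bearing C6, so only the hydrogen on that face is replaced and H12 stays on the face of C18. The step needs insertion to outrun 1,2-hydride shift from C16 and insertion at other sites: bulky triphenylacetate ligands and low temperature disfavour the hydride shift, while C5–H and C19–H lie on the far side of C16, C7–H is anti to C16, insertion at C20 would give a β-lactone and cyclopropanation of C10=C11 would need a four-membered ring. The carbamate keeps nitrogen non-basic, so no ammonium ylide should form.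

Step 16
Reactants: 22 pentacyclic lactone
Product: 23 CNP0221997.1 (target; 3S,6S,7R,12S,15S,17S)
Conditions: LiAlH4 (excess), THF, 0 °C → reflux; Fieser work-up
Reagents that add atoms: none
Why: Global hydride reduction: the lactone gives both CH2OH groups (C20 and C21), the Boc carbamate is reduced to N-methyl and the pivalate is cleaved to the C3 alcohol; the tetrasubstituted alkene and all stereocentres are untouched.

Compound list
1 | methyl (3S)-3-hydroxypentanoate | CC[C@H](O)CC(=O)OC | starting material
2 | (3S)-pentane-1,3-diol | CC[C@H](O)CCO | intermediate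
3 | (3S)-1-iodopentan-3-ol | CC[C@H](O)CCI | intermediate
4 | (3S)-1-iodopentan-3-yl pivalate | CC[C@H](OC(=O)C(C)(C)C)CCI | intermediate
5 | tert-butyl 2-oxo-2,5-dihydro-1H-pyrrole-1-carboxylate | O=C1C=CCN1C(=O)OC(C)(C)C | starting material
6 | tert-butyl (4S)-4-ethenyl-2-oxopyrrolidine-1-carboxylate | O=C1C[C@@H](C=C)CN1C(=O)OC(C)(C)C | intermediate
7 | 1,2-dibromocyclopent-1-ene | BrC1=C(Br)CCC1 | starting material
8 | tert-butyl (4R)-4-[2-(9-borabicyclo[3.3.1]nonan-9-yl)ethyl]-2-oxopyrrolidine-1-carboxylate | O=C1C[C@@H](CCB2C3CCCC2CCC3)CN1C(=O)OC(C)(C)C | intermediate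
9 | tert-butyl (4R)-4-[2-(2-bromocyclopent-1-en-1-yl)ethyl]-2-oxopyrrolidine-1-carboxylate | O=C1C[C@@H](CCC2=C(Br)CCC2)CN1C(=O)OC(C)(C)C | intermediate
10 | tert-butyl (3R,4R)-4-[2-(2-bromocyclopent-1-en-1-yl)ethyl]-2-oxo-3-[(3S)-3-(pivaloyloxy)pentyl]pyrrolidine-1-carboxylate (3,4-trans) | CC[C@H](OC(=O)C(C)(C)C)CC[C@H]1C(=O)N(C(=O)OC(C)(C)C)C[C@@H]1CCC2=C(Br)CCC2 | intermediate
11 | tert-butyl (3R,4R)-3-allyl-4-[2-(2-bromocyclopent-1-en-1-yl)ethyl]-2-oxo-3-[(3S)-3-(pivaloyloxy)pentyl]pyrrolidine-1-carboxylate (allyl trans to the C4 side chain) | CC[C@H](OC(=O)C(C)(C)C)CC[C@]1(CC=C)C(=O)N(C(=O)OC(C)(C)C)C[C@@H]1CCC2=C(Br)CCC2 | intermediate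
12 | tert-butyl N-{2-[2-(2-bromocyclopent-1-en-1-yl)ethyl]-3-(hydroxymethyl)-3-[(3S)-3-(pivaloyloxy)pentyl]hex-5-en-1-yl}carbamate (C6, C7 as in 11) | CC[C@H](OC(=O)C(C)(C)C)CC[C@](CC=C)(CO)[C@H](CNC(=O)OC(C)(C)C)CCC1=C(Br)CCC1 | intermediate
13 | acrylate ester of 12 at the C20 oxygen | CC[C@H](OC(=O)C(C)(C)C)CC[C@](CC=C)(COC(=O)C=C)[C@H](CNC(=O)OC(C)(C)C)CCC1=C(Br)CCC1 | intermediate
14 | C18 aldehyde (allyl of 13 cleaved to CH2CHO) | CC[C@H](OC(=O)C(C)(C)C)CC[C@](CC=O)(COC(=O)C=C)[C@H](CNC(=O)OC(C)(C)C)CCC1=C(Br)CCC1 | intermediate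
15 | tert-butyl 4-[(acryloyloxy)methyl]-5-[2-(2-bromocyclopent-1-en-1-yl)ethyl]-2-hydroxy-4-[(3S)-3-(pivaloyloxy)pentyl]piperidine-1-carboxylate (cyclic hemiaminal, C18 epimers) | CC[C@H](OC(=O)C(C)(C)C)CC[C@@]1(COC(=O)C=C)CC(O)N(C(=O)OC(C)(C)C)C[C@@H]1CCC2=C(Br)CCC2 | intermediate
16 | pyrrolidine enamine of aldehyde 14 | CC[C@H](OC(=O)C(C)(C)C)CC[C@](C=CN1CCCC1)(COC(=O)C=C)[C@H](CNC(=O)OC(C)(C)C)CCC2=C(Br)CCC2 | intermediate
17 | bicyclic hemiaminal lactone (N-Boc-2-hydroxypiperidine fused at C17–C6 to the seven-membered lactone; mixture at C17, C18) | CC[C@H](OC(=O)C(C)(C)C)CC[C@@]12COC(=O)CCC1C(O)N(C(=O)OC(C)(C)C)C[C@@H]2CCC3=C(Br)CCC3 | intermediate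
18 | enecarbamate lactone (C17=C18) | CC[C@H](OC(=O)C(C)(C)C)CC[C@@]12COC(=O)CCC1=CN(C(=O)OC(C)(C)C)C[C@@H]2CCC3=C(Br)CCC3 | intermediate
19 | tetracyclic lactone (rings A, B, D and lactone; C18H2; N-Boc) | CC[C@H](OC(=O)C(C)(C)C)CC[C@@]12COC(=O)CC[C@]1(CN(C(=O)OC(C)(C)C)C[C@@H]2CC3)C4=C3CCC4 | intermediate
20 | α-trifluoroacetyl lactone (C15–COCF3) | CC[C@H](OC(=O)C(C)(C)C)CC[C@@]12COC(=O)C(C(=O)C(F)(F)F)C[C@]1(CN(C(=O)OC(C)(C)C)C[C@@H]2CC3)C4=C3CCC4 | intermediate
21 | α-diazo lactone (C15=N2) | CC[C@H](OC(=O)C(C)(C)C)CC[C@@]12COC(=O)C(=[N+]=[N-])C[C@]1(CN(C(=O)OC(C)(C)C)C[C@@H]2CC3)C4=C3CCC4 | intermediate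
22 | pentacyclic lactone (ring C closed; lactone C21(=O)–O–C20; N-Boc; C3 pivalate) | CC[C@H](OC(=O)C(C)(C)C)CC[C@]1(CO5)[C@H]2CCC3=C4[C@@H](CC3)[C@@H](C5=O)C[C@]41CN(C(=O)OC(C)(C)C)C2 | intermediate
23 | CNP0221997.1 (3S,6S,7R,12S,15S,17S; N-methyl triol) | CC[C@H](O)CC[C@]1(CO)[C@H]2CCC3=C4[C@@H](CC3)[C@@H](CO)C[C@]41CN(C)C2 | target

Total step count: 16. Longest linear sequence: 14 steps (steps 1–3 from compound 1, then steps 6–16). The branch from compound 5 (steps 4–16) is 13 steps and joins the iodide branch at step 6.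

Steps most likely to fail

Step 15 (key step). The carbenoid may lose itself by 1,2-hydride migration from C16 to an unsaturated lactone faster than it inserts, or insertion may be slow because the seven-membered lactone cannot bring the carbene close enough to C12–H. Fallback (ionic instead of carbenoid, setting out from 19 and returning at 22): sensitised photo-oxygenation of 19 (O2, tetraphenylporphyrin, hν, CH2Cl2, −40 °C; then PPh3). Singlet oxygen should bond to the less hindered alkene carbon C10 and, in the Schenck ene reaction, take the only allylic hydrogen on the C11 side (C12–H). This gives the transposed tertiary allylic alcohol F1 (C10–OH, C11=C12). LiHMDS/TMSCl (2.5 equiv each, THF, −78 °C) gives the trimethylsilyl ketene acetal and C10 silyl ether F2. Catalytic TMSOTf (CH2Cl2, −78 °C) ionises the allylic silyl ether to the ring B allyl cation. The tethered ketene acetal should capture it at C12 from the same face as in the main route (intramolecular Mukaiyama-type allylic alkylation, five-membered ring closure), regenerating C10=C11 and giving 22.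

Step 13. Hydride may reduce the vinylpalladium species before the slow 7-exo carbopalladation onto the hindered trisubstituted enecarbamate, so that the bromide is simply lost. Fallback (enolate alkenylation instead of Heck, setting out from 17 and returning at 19): Pd(OAc)2, rac-BINAP, Cs2CO3, dioxane, 80 °C. The open-chain aldehyde tautomer of 17 is α-alkenylated intramolecularly by the vinyl bromide through its palladium enolate. The new α-quaternary aldehyde re-closes with the carbamate NH to the tetracyclic hemiaminal F3; only the C17 epimer with the formyl carbon cis to the C19 arm can close ring D, which checks the configuration. Et3SiH, BF3·OEt2 (CH2Cl2, −78 °C) then reduces the N-acyliminium ion to 19.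

Step 11. Pyrrolidine may add to the acrylate, or the acrylate may oligomerise, faster than the 7-endo ring closure takes place. Fallback (intermolecular Stork alkylation and separate lactonisation, setting out from 12 and returning at 18): Ac2O/pyridine gives the C20 acetate F4. K2OsO4/NaIO4 gives the cyclic hemiaminal F5. The preformed pyrrolidine enamine with methyl acrylate (MeCN, reflux; aqueous AcOH) gives the C17-alkylated hemiaminal ester F6. (CF3CO)2O/2,6-lutidine gives the enecarbamate F7. LiOH (THF/MeOH/H2O, 0 °C → rt) cleaves the acetate and the methyl ester, sparing the hindered pivalate, and gives the hydroxy acid F8. Yamaguchi lactonisation (2,4,6-trichlorobenzoyl chloride, Et3N; DMAP, toluene, high dilution) closes the seven-membered lactone to 18.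

Further compounds
F1 | step 15 | tertiary allylic alcohol from 19 (C10–OH, C11=C12) | CC[C@H](OC(=O)C(C)(C)C)CC[C@@]12COC(=O)CC[C@]1(CN(C(=O)OC(C)(C)C)C[C@@H]2CC3)C4=CCCC34O
F2 | step 15 | trimethylsilyl ketene acetal and C10 trimethylsilyl ether of F1 | CC[C@H](OC(=O)C(C)(C)C)CC[C@@]12COC(O[Si](C)(C)C)=CC[C@]1(CN(C(=O)OC(C)(C)C)C[C@@H]2CC3)C4=CCCC34O[Si](C)(C)C
F3 | step 13 | tetracyclic hemiaminal (19 with C18–OH) | CC[C@H](OC(=O)C(C)(C)C)CC[C@@]12COC(=O)CC[C@]1(C(O)N(C(=O)OC(C)(C)C)C[C@@H]2CC3)C4=C3CCC4
F4 | step 11 | C20 acetate of 12 | CC[C@H](OC(=O)C(C)(C)C)CC[C@](CC=C)(COC(C)=O)[C@H](CNC(=O)OC(C)(C)C)CCC1=C(Br)CCC1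
F5 | step 11 | cyclic hemiaminal acetate | CC[C@H](OC(=O)C(C)(C)C)CC[C@@]1(COC(C)=O)CC(O)N(C(=O)OC(C)(C)C)C[C@@H]1CCC2=C(Br)CCC2
F6 | step 11 | C17-(2-methoxycarbonylethyl) hemiaminal acetate | CC[C@H](OC(=O)C(C)(C)C)CC[C@@]1(COC(C)=O)C(CCC(=O)OC)C(O)N(C(=O)OC(C)(C)C)C[C@@H]1CCC2=C(Br)CCC2
F7 | step 11 | enecarbamate methyl ester acetate | CC[C@H](OC(=O)C(C)(C)C)CC[C@@]1(COC(C)=O)C(CCC(=O)OC)=CN(C(=O)OC(C)(C)C)C[C@@H]1CCC2=C(Br)CCC2
F8 | step 11 | enecarbamate hydroxy acid | CC[C@H](OC(=O)C(C)(C)C)CC[C@@]1(CO)C(CCC(=O)O)=CN(C(=O)OC(C)(C)C)C[C@@H]1CCC2=C(Br)CCC2
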